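**Plan**
1. Cuts: C4(middle)–C8(bottom) first, then C4(top)–C6(middle). The middle and bottom units come from natural (−)-epicatechin, tetra-O-benzylated and esterified with 3,4,5-tris(benzyloxy)benzoyl chloride; the top unit is built de novo.
2. The top pyran ring (O1–C2–C3–C4–C4a–C8a), its 3-O-gallate and the C4–C6 bond are cut back together to a cis-2-aryl-2,3-dihydrobenzofuran-3-carbaldehyde, the same aroyl chloride and a C8-brominated middle unit.
3. Enabling feature: C4a of ring A is ortho/para to O1, O5 and O7 and can bridge C3 and the aldehyde carbon, and the ester C=O placed on that carbon lies 1,2 to C3. Aryl migration (five- to six-membered ring) therefore ends in the C3/C4 dioxolanylium ion onto which the 3-gallate/4-aryl array of the target maps.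
4. Forward: ether formation, Br/Li exchange–oxalate, diazo ester, rhodium carbenoid C–H insertion (dihydrofuran ring), partial reduction; then ring expansion with capture at C6 of the middle unit (top pyran ring and first interflavan bond); silver-mediated C4–C8 coupling with the bottom unit; hydrogenolysis.
5. Stereochemistry: top C2 from the catalyst-controlled insertion; top C3 by stereospecific inversion in the aryl shift; both C4 centres by attack anti to the neighbouring 3-O-gallate; the four C2/C3 centres of the middle and bottom units from the natural product.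
6. The 4→6 regiochemistry rests on bromine at C8 of the middle unit and at C6/C8 of the top unit (from tribromophloroglucinol); all bromine and benzyl-type groups leave in the last step.

Key step: step 11

Remark: compounds 1, 2, 11 and 13 are taken as purchasable, and the sense of induction of Rh2(PTTL)4 in step 4 is not assigned in advance.

Step 1
Reactants: 1 2,4,6-tribromobenzene-1,3,5-triol; 2 3,4-bis(benzyloxy)benzyl chloride (3.3 equiv)
Product: 3 1,3,5-tribromo-2,4,6-tris{[3,4-bis(benzyloxy)phenyl]methoxy}benzene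
Conditions: K2CO3, KI (cat.), DMF, 60 °C
Reagents that add atoms: 3,4-bis(benzyloxy)benzyl chloride (compound 2, three equivalents are built in), ClCc1ccc(OCc2ccccc2)c(OCc2ccccc2)c1
Why: Williamson ether synthesis: each of the three bromine-flanked, acidic phenols is O-alkylated by one molecule of the benzylic chloride, and C-alkylation is impossible because every ring carbon is substituted; no stereocentre is formed.

Step 2
Reactants: 3
Product: 5 methyl 2-(3,5-dibromo-2,4,6-tris{[3,4-bis(benzyloxy)phenyl]methoxy}phenyl)-2-oxoacetate, via aryllithium 4 (not isolated)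
Conditions: n-BuLi (1.0 equiv), THF, −78 °C; then transfer into (CO2Me)2 (3 equiv), THF, −78 °C; aq. NH4Cl
Reagents that add atoms: dimethyl oxalate, COC(=O)C(=O)OC
Why: Bromine–lithium exchange on one of three equivalent C–Br bonds (the monolithio arene, held between two ether oxygens, should not exchange again at −78 °C) followed by acylation of the aryllithium with excess dimethyl oxalate, the standard route to aryl glyoxylates; no stereocentre.

Step 3
Reactants: 5
Product: 7 methyl 2-diazo-2-(3,5-dibromo-2,4,6-tris{[3,4-bis(benzyloxy)phenyl]methoxy}phenyl)acetate, via tosylhydrazone 6 (not isolated)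
Conditions: TsNHNH2, toluene, 80 °C; then DBU, CH2Cl2, 0 °C → rt
Reagents that add atoms: p-toluenesulfonohydrazide, Cc1ccc(cc1)S(=O)(=O)NN
Why: Condensation to the tosylhydrazone and base-induced loss of sulfinate (Bamford–Stevens-type diazo formation from an α-keto ester hydrazone) should give the aryl diazoacetate; no stereocentre.

Step 4
Reactants: 7
Product: 8 methyl (2S,3R)-2-[3,4-bis(benzyloxy)phenyl]-4,6-bis{[3,4-bis(benzyloxy)phenyl]methoxy}-5,7-dibromo-2,3-dihydro-1-benzofuran-3-carboxylate (2,3-cis)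
Conditions: Rh2(PTTL)4 (dirhodium tetrakis[N-phthaloyl-tert-leucinate], 1 mol %, the enantiomer that gives the (2S,3R) product), toluene, −60 → −20 °C
Reagents that add atoms: none
Why: Intramolecular C–H insertion of the rhodium carbenoid into the benzylic ether C–H of an ortho 3,4-bis(benzyloxy)benzyloxy arm (the two ortho arms are interchanged by rotation about the aryl–carbenoid bond, so both give the same product) closes the dihydrofuran ring, and the chiral carboxylate ligands set C2 (S) and C3 (R) in the kinetically favoured cis relationship, as in the known cis-selective synthesis of 2-aryl-2,3-dihydrobenzofuran-3-carboxylates.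

Step 5
Reactants: 8
Product: 10 (2S,3R)-2-[3,4-bis(benzyloxy)phenyl]-4,6-bis{[3,4-bis(benzyloxy)phenyl]methoxy}-5,7-dibromo-2,3-dihydro-1-benzofuran-3-carbaldehyde (2,3-cis), via aluminium hemiacetal 9 (not isolated)
Conditions: i-Bu2AlH (1.2 equiv), toluene/CH2Cl2, −78 °C; MeOH, then aq. potassium sodium tartrate (KNaC4H4O6); used crude at once
Reagents that add atoms: none
Why: Partial reduction of the ester: the aluminium hemiacetal should be stable at −78 °C and release the aldehyde only on neutral work-up, so the base-labile cis C3 centre is not epimerised, and aryl bromides and benzyl ethers are inert to i-Bu2AlH at this temperature.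

Step 6
Reactants: 11 (−)-epicatechin
Product: 12 (2R,3R)-5,7-bis(benzyloxy)-2-[3,4-bis(benzyloxy)phenyl]-3,4-dihydro-2H-chromen-3-ol (5,7,3',4'-tetra-O-benzylepicatechin)
Conditions: BnBr (4.4 equiv), K2CO3, DMF, 0 °C → rt, argon
Reagents that add atoms: benzyl bromide, BrCc1ccccc1
Why: Williamson O-benzylation: the weak base deprotonates only the four phenols, so the secondary 3-hydroxyl stays free and the C2 and C3 centres are untouched at room temperature under exclusion of air.

Step 7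
Reactants: 12; 13 3,4,5-tris(benzyloxy)benzoyl chloride (1.3 equiv)
Product: 14 (2R,3R)-5,7-bis(benzyloxy)-2-[3,4-bis(benzyloxy)phenyl]-3,4-dihydro-2H-chromen-3-yl 3,4,5-tris(benzyloxy)benzoate (hepta-O-benzyl-epicatechin gallate)
Conditions: Et3N (2 equiv), DMAP (0.2 equiv), CH2Cl2, 0 °C → rt
Reagents that add atoms: none
Why: DMAP-catalysed acylation of the only free hydroxyl group by the aroyl chloride (nucleophilic acyl substitution via the N-acylpyridinium ion) gives the 3-O-gallate with retention at C3, since no bond to the stereocentre is broken.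

Step 8
Reactants: 14
Product: 15 hepta-O-benzyl-4β-(2-ethoxyethoxy)epicatechin 3-O-gallate (2,3-cis-3,4-trans)
Conditions: DDQ (2 equiv), 2-ethoxyethanol (5 equiv), CH2Cl2, rt
Reagents that add atoms: 2-ethoxyethanol, CCOCCO
Why: Benzylic oxidation with DDQ: hydride abstraction from C4 gives the ring-A-stabilised cation, which 2-ethoxyethanol captures on the face anti to the axial 3-O-gallate, setting C4 as 4β (3,4-trans); the gallate benzyl ethers on the ester-deactivated ring are not oxidised.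

Step 9
Reactants: 15
Product: 16 8-bromo-hepta-O-benzyl-4β-(2-ethoxyethoxy)epicatechin 3-O-gallate
Conditions: NBS (1.05 equiv), CH2Cl2, −78 → 0 °C
Reagents that add atoms: N-bromosuccinimide, O=C1CCC(=O)N1Br
Why: Electrophilic aromatic bromination: C8 is the most reactive position of the benzylated ring A, so one equivalent of NBS should cap it and leave C6 as the only nucleophilic carbon; no stereocentre changes.

Step 10
Reactants: 16
Product: 17 8-bromo-hepta-O-benzyl-4β-[(2,6-dimethylphenyl)sulfanyl]epicatechin 3-O-gallate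
Conditions: 2,6-Me2C6H3SH (3 equiv), BF3·OEt2 (0.3 equiv), CH2Cl2, −78 → −30 °C
Reagents that add atoms: 2,6-dimethylbenzenethiol, Cc1cccc(C)c1S
Why: Lewis-acid ionisation of the C4 ether to the benzylic cation and capture by the thiol anti to the participating 3-O-gallate (thiolysis-type C4 exchange) should give the 4β thioether, which is inert to hard Lewis acids.

Step 11
Reactants: 10; 13 3,4,5-tris(benzyloxy)benzoyl chloride; 17
Product: 20 top–middle (4β→6) dimer thioether: 6,8-dibromo-3',4'-di-O-benzyl-5,7-bis-O-[3,4-bis(benzyloxy)benzyl]epicatechin 3-O-(tri-O-benzylgallate)-(4β→6)-8-bromo-5,7,3',4'-tetra-O-benzyl-4β-[(2,6-dimethylphenyl)sulfanyl]epicatechin 3-O-(tri-O-benzylgallate), via 1-chloroalkyl gallate 18 (not isolated), via 4-chloroflavan gallate 19 (not isolated)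
Conditions: 13 (1.3 equiv), ZnCl2 (1.0 equiv), CH2Cl2, −40 → 0 °C; then 17 (2 equiv), 2,6-di-tert-butyl-4-methylpyridine (1.5 equiv), −40 → 0 °C
Reagents that add atoms: none
Why: Proposed new method: ZnCl2 adds the aroyl chloride across the aldehyde C=O (1-chloroalkyl gallate) and re-ionises it to an O-acyl oxocarbenium ion pair; C4a of ring A, ortho/para to O1, O5 and O7, attacks this carbon ipso (phenonium bridge between the former aldehyde carbon and C3), the gallate carbonyl oxygen opens the bridge at C3 from the rear, and the resulting cis-fused 2-aryl-1,3-dioxolan-2-ylium ion (resting as the 4-chloride) is attacked at C4 by C6 of 17. The closest known reaction types are phenonium-mediated 1,2-aryl shifts (neophyl and semipinacol rearrangements), the acyloxy shift of enol ester epoxides, and Lewis-acid couplings of 3-O-acyl-4-X-flavans with flavan nucleophiles. The pyran ring closes by ring expansion: the C4–C4a bond forms by 3-exo ipso attack and the old C3–C4a bond breaks, so the five-membered O1–C2–C3–C4a–C8a ring becomes six-membered with the aldehyde carbon inserted as C4, while the transient dioxolanylium ring closes by 5-exo attack of the carbonyl oxygen. C2 is carried over unchanged; C3 is inverted stereospecifically because the acyl oxygen enters anti to the departing aryl group, which turns the 2,3-cis dihydrobenzofuran into the 2,3-cis flavan ester; C4 is set by attack of the arene anti to the participating 3-O-gallate (3,4-trans, 4β). The step needs aryl over hydride or C2 migration, secured by the ipso nucleophilicity of the trioxygenated ring A and by the carbenium rotamer in which the C3–H bond lies in the nodal plane, and bond formation only at C6 of 17, secured by bromine at C8 of 17 and at C6 and C8 of the electrophile; the hard Lewis acid should leave the hindered aryl thioether intact.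

Step 12
Reactants: 20; 14 (4 equiv)
Product: 21 protected trimer: the top unit of 20-(4β→6)-8-bromo-5,7,3',4'-tetra-O-benzylepicatechin 3-O-(tri-O-benzylgallate)-(4β→8)-hepta-O-benzylepicatechin 3-O-gallate
Conditions: AgBF4 (2 equiv), 2,6-di-tert-butyl-4-methylpyridine (2 equiv), THF/CH2Cl2, 0 °C, dark
Reagents that add atoms: none
Why: Thiophilic activation of the benzylic C4–S bond by AgBF4 gives the C4 cation of the middle unit, which is attacked anti to the participating 3-O-gallate (4β) by C8, the most nucleophilic carbon of the excess bottom unit (Friedel–Crafts-type interflavan coupling); the electrophile has no free ring A position and cannot self-condense.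

Step 13
Reactants: 21
Product: 22 (−)-epicatechin 3-O-gallate-(4β→6)-(−)-epicatechin 3-O-gallate-(4β→8)-(−)-epicatechin 3-O-gallate (CNP0183218.1)
Conditions: H2 (1 atm), Pd(OH)2/C, Et3N (4 equiv), THF/MeOH/H2O, rt
Reagents that add atoms: none
Why: Catalytic hydrogenolysis should cleave all twenty-three benzyl ethers and the two 3,4-bis(benzyloxy)benzyl aryl ethers and reduce the three aryl C–Br bonds (HBr taken up by Et3N), while esters, interflavan bonds and all stereocentres are untouched.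

**Compound list**
1 | 2,4,6-tribromobenzene-1,3,5-triol | Oc1c(Br)c(O)c(Br)c(O)c1Br | starting material
2 | 3,4-bis(benzyloxy)benzyl chloride | ClCc1ccc(OCc2ccccc2)c(OCc2ccccc2)c1 | starting material
3 | 1,3,5-tribromo-2,4,6-tris{[3,4-bis(benzyloxy)phenyl]methoxy}benzene | Brc1c(OCc2ccc(OCc3ccccc3)c(OCc3ccccc3)c2)c(Br)c(OCc2ccc(OCc3ccccc3)c(OCc3ccccc3)c2)c(Br)c1OCc1ccc(OCc2ccccc2)c(OCc2ccccc2)c1 | intermediate
4 | 3,5-dibromo-2,4,6-tris{[3,4-bis(benzyloxy)phenyl]methoxy}phenyllithium | [Li]c1c(OCc2ccc(OCc3ccccc3)c(OCc3ccccc3)c2)c(Br)c(OCc2ccc(OCc3ccccc3)c(OCc3ccccc3)c2)c(Br)c1OCc1ccc(OCc2ccccc2)c(OCc2ccccc2)c1 | intermediate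
5 | methyl 2-(3,5-dibromo-2,4,6-tris{[3,4-bis(benzyloxy)phenyl]methoxy}phenyl)-2-oxoacetate | COC(=O)C(=O)c1c(OCc2ccc(OCc3ccccc3)c(OCc3ccccc3)c2)c(Br)c(OCc2ccc(OCc3ccccc3)c(OCc3ccccc3)c2)c(Br)c1OCc1ccc(OCc2ccccc2)c(OCc2ccccc2)c1 | intermediate
6 | N-tosylhydrazone of 5 | COC(=O)C(=NNS(=O)(=O)c1ccc(C)cc1)c1c(OCc2ccc(OCc3ccccc3)c(OCc3ccccc3)c2)c(Br)c(OCc2ccc(OCc3ccccc3)c(OCc3ccccc3)c2)c(Br)c1OCc1ccc(OCc2ccccc2)c(OCc2ccccc2)c1 | intermediate
7 | methyl 2-diazo-2-(3,5-dibromo-2,4,6-tris{[3,4-bis(benzyloxy)phenyl]methoxy}phenyl)acetate | COC(=O)C(=[N+]=[N-])c1c(OCc2ccc(OCc3ccccc3)c(OCc3ccccc3)c2)c(Br)c(OCc2ccc(OCc3ccccc3)c(OCc3ccccc3)c2)c(Br)c1OCc1ccc(OCc2ccccc2)c(OCc2ccccc2)c1 | intermediate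
8 | methyl (2S,3R)-2-[3,4-bis(benzyloxy)phenyl]-4,6-bis{[3,4-bis(benzyloxy)phenyl]methoxy}-5,7-dibromo-2,3-dihydro-1-benzofuran-3-carboxylate (cis) | COC(=O)[C@@H]1c2c(OCc3ccc(OCc4ccccc4)c(OCc4ccccc4)c3)c(Br)c(OCc3ccc(OCc4ccccc4)c(OCc4ccccc4)c3)c(Br)c2O[C@@H]1c1ccc(OCc2ccccc2)c(OCc2ccccc2)c1 | intermediate
9 | diisobutylaluminium methyl hemiacetal of aldehyde 10 (either configuration at the hemiacetal carbon) | COC(O[Al](CC(C)C)CC(C)C)[C@@H]1c2c(OCc3ccc(OCc4ccccc4)c(OCc4ccccc4)c3)c(Br)c(OCc3ccc(OCc4ccccc4)c(OCc4ccccc4)c3)c(Br)c2O[C@@H]1c1ccc(OCc2ccccc2)c(OCc2ccccc2)c1 | intermediate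
10 | (2S,3R)-2-[3,4-bis(benzyloxy)phenyl]-4,6-bis{[3,4-bis(benzyloxy)phenyl]methoxy}-5,7-dibromo-2,3-dihydro-1-benzofuran-3-carbaldehyde (cis) | O=C[C@@H]1c2c(OCc3ccc(OCc4ccccc4)c(OCc4ccccc4)c3)c(Br)c(OCc3ccc(OCc4ccccc4)c(OCc4ccccc4)c3)c(Br)c2O[C@@H]1c1ccc(OCc2ccccc2)c(OCc2ccccc2)c1 | intermediate
11 | (−)-epicatechin | O[C@@H]1Cc2c(O)cc(O)cc2O[C@@H]1c1ccc(O)c(O)c1 | starting material
12 | 5,7,3',4'-tetra-O-benzyl-(−)-epicatechin | O[C@@H]1Cc2c(OCc3ccccc3)cc(OCc3ccccc3)cc2O[C@@H]1c1ccc(OCc2ccccc2)c(OCc2ccccc2)c1 | intermediate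
13 | 3,4,5-tris(benzyloxy)benzoyl chloride | O=C(Cl)c1cc(OCc2ccccc2)c(OCc2ccccc2)c(OCc2ccccc2)c1 | starting material
14 | hepta-O-benzyl-(−)-epicatechin 3-O-gallate | O=C(O[C@@H]1Cc2c(OCc3ccccc3)cc(OCc3ccccc3)cc2O[C@@H]1c1ccc(OCc2ccccc2)c(OCc2ccccc2)c1)c1cc(OCc2ccccc2)c(OCc2ccccc2)c(OCc2ccccc2)c1 | intermediate
15 | hepta-O-benzyl-4β-(2-ethoxyethoxy)epicatechin 3-O-gallate | O=C(O[C@@H]1[C@@H](OCCOCC)c2c(OCc3ccccc3)cc(OCc3ccccc3)cc2O[C@@H]1c1ccc(OCc2ccccc2)c(OCc2ccccc2)c1)c1cc(OCc2ccccc2)c(OCc2ccccc2)c(OCc2ccccc2)c1 | intermediate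
16 | 8-bromo-hepta-O-benzyl-4β-(2-ethoxyethoxy)epicatechin 3-O-gallate | O=C(O[C@@H]1[C@@H](OCCOCC)c2c(OCc3ccccc3)cc(OCc3ccccc3)c(Br)c2O[C@@H]1c1ccc(OCc2ccccc2)c(OCc2ccccc2)c1)c1cc(OCc2ccccc2)c(OCc2ccccc2)c(OCc2ccccc2)c1 | intermediate
17 | 8-bromo-hepta-O-benzyl-4β-[(2,6-dimethylphenyl)sulfanyl]epicatechin 3-O-gallate | O=C(O[C@@H]1[C@@H](Sc2c(C)cccc2C)c2c(OCc3ccccc3)cc(OCc3ccccc3)c(Br)c2O[C@@H]1c1ccc(OCc2ccccc2)c(OCc2ccccc2)c1)c1cc(OCc2ccccc2)c(OCc2ccccc2)c(OCc2ccccc2)c1 | intermediate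
18 | chloro[(2,3-cis)-dihydrobenzofuran-3-yl of 10]methyl 3,4,5-tris(benzyloxy)benzoate (both epimers at the CHCl carbon) | O=C(OC(Cl)[C@@H]1c2c(OCc3ccc(OCc4ccccc4)c(OCc4ccccc4)c3)c(Br)c(OCc3ccc(OCc4ccccc4)c(OCc4ccccc4)c3)c(Br)c2O[C@@H]1c1ccc(OCc2ccccc2)c(OCc2ccccc2)c1)c1cc(OCc2ccccc2)c(OCc2ccccc2)c(OCc2ccccc2)c1 | intermediate
19 | 6,8-dibromo-4β-chloro-3',4'-di-O-benzyl-5,7-bis-O-[3,4-bis(benzyloxy)benzyl]epicatechin 3-O-(tri-O-benzylgallate) (2,3-cis-3,4-trans) | O=C(O[C@@H]1[C@@H](Cl)c2c(OCc3ccc(OCc4ccccc4)c(OCc4ccccc4)c3)c(Br)c(OCc3ccc(OCc4ccccc4)c(OCc4ccccc4)c3)c(Br)c2O[C@@H]1c1ccc(OCc2ccccc2)c(OCc2ccccc2)c1)c1cc(OCc2ccccc2)c(OCc2ccccc2)c(OCc2ccccc2)c1 | intermediate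
20 | top–middle (4β→6) dimer thioether (name as in step 11) | O=C(O[C@@H]1[C@@H](c2c(OCc4ccccc4)c(Br)c3c(c2OCc2ccccc2)[C@H](Sc2c(C)cccc2C)[C@@H](OC(=O)c2cc(OCc4ccccc4)c(OCc4ccccc4)c(OCc4ccccc4)c2)[C@@H](c2ccc(OCc4ccccc4)c(OCc4ccccc4)c2)O3)c2c(OCc3ccc(OCc4ccccc4)c(OCc4ccccc4)c3)c(Br)c(OCc3ccc(OCc4ccccc4)c(OCc4ccccc4)c3)c(Br)c2O[C@@H]1c1ccc(OCc2ccccc2)c(OCc2ccccc2)c1)c1cc(OCc2ccccc2)c(OCc2ccccc2)c(OCc2ccccc2)c1 | intermediate
21 | protected trimer (name as in step 12) | O=C(O[C@@H]1[C@@H](c2c(OCc4ccccc4)c(Br)c3c(c2OCc2ccccc2)[C@H](c2c(OCc4ccccc4)cc(OCc4ccccc4)c5c2O[C@H](c2ccc(OCc4ccccc4)c(OCc4ccccc4)c2)[C@H](OC(=O)c2cc(OCc4ccccc4)c(OCc4ccccc4)c(OCc4ccccc4)c2)C5)[C@@H](OC(=O)c2cc(OCc4ccccc4)c(OCc4ccccc4)c(OCc4ccccc4)c2)[C@@H](c2ccc(OCc4ccccc4)c(OCc4ccccc4)c2)O3)c2c(OCc3ccc(OCc4ccccc4)c(OCc4ccccc4)c3)c(Br)c(OCc3ccc(OCc4ccccc4)c(OCc4ccccc4)c3)c(Br)c2O[C@@H]1c1ccc(OCc2ccccc2)c(OCc2ccccc2)c1)c1cc(OCc2ccccc2)c(OCc2ccccc2)c(OCc2ccccc2)c1 | intermediate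
22 | (−)-epicatechin 3-O-gallate-(4β→6)-(−)-epicatechin 3-O-gallate-(4β→8)-(−)-epicatechin 3-O-gallate | O=C(O[C@@H]1[C@@H](c2c(O)cc3c(c2O)[C@H](c2c(O)cc(O)c4c2O[C@H](c2ccc(O)c(O)c2)[C@H](OC(=O)c2cc(O)c(O)c(O)c2)C4)[C@@H](OC(=O)c2cc(O)c(O)c(O)c2)[C@@H](c2ccc(O)c(O)c2)O3)c2c(O)cc(O)cc2O[C@@H]1c1ccc(O)c(O)c1)c1cc(O)c(O)c(O)c1 | target

**Step count**
Total: 13 steps. Longest linear sequence: 8 steps (steps 1–5, 11, 12, 13, from compound 1); the middle-unit branch from compound 11 (steps 6–10, then 11, 12, 13) is equally long and joins at step 11.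

**Steps most likely to fail**

Step 11 (Proposed new method). What may go wrong:
- hydride or C2 migration to the acyloxycarbenium centre in place of aryl migration, followed by proton loss to an aromatic benzofuran or by formation of the C3 epimer;
- Lewis-acid enolisation and cis-to-trans epimerisation of the aldehyde before it is acylated;
- slow capture of the cation by the hindered, bromine-deactivated C6, which leaves time for loss of the acid-labile 3,4-bis(benzyloxy)benzyl ethers.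

Fallback (known chemistry; it gives up the de novo origin of the upper pyran ring). It sets out from 16 and 17. The bromine-capped 4-alkoxy electrophile 16 is condensed with an excess of 17 under BF3·OEt2 (CH2Cl2, −78 → −20 °C), the hard Lewis acid ionising only the C4–O bond, to give the all-benzyl (4β→6) dimer thioether F1. F1 is coupled with 14 under AgBF4 as in step 12 to give the all-benzyl protected trimer F2, and hydrogenolysis as in step 13 returns to the route at target 22.

Step 4. What may go wrong: insufficient enantiofacial or cis/trans control by the chiral dirhodium carboxylate, because the carbenoid carbon is flanked by two ortho ether arms and the aryl group is twisted out of conjugation, which makes the carbenoid less discriminating.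

Fallback. It sets out from 7. Cyclisation with achiral Rh2(OAc)4 should give the cis ester as a racemate, that is 8 together with its mirror image, methyl (2R,3S)-ester F3. The enantiomers are separated by preparative chromatography on a chiral stationary phase, and the route is rejoined at 8.

Step 12. What may go wrong: incomplete ionisation of the very hindered C4–S bond, or attack of the cation at C6 in place of C8 of the bottom unit, giving the regioisomeric linkage.

Fallback. It sets out from 20. Silver-mediated exchange of the thio group for an alkoxy group (AgBF4, 2-ethoxyethanol, THF, 0 °C) gives the 4β-(2-ethoxyethoxy) dimer F4. F4 is condensed with an excess of 14 under catalytic Me3SiOTf in CH2Cl2 at −78 °C (the low-temperature O-leaving-group protocol, which favours C8), and the route is rejoined at 21.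

**Further compounds**
F1 | step 11 | 8-bromo-hepta-O-benzylepicatechin 3-O-gallate-(4β→6)-8-bromo-hepta-O-benzyl-4β-[(2,6-dimethylphenyl)sulfanyl]epicatechin 3-O-gallate | O=C(O[C@@H]1[C@@H](c2c(OCc4ccccc4)c(Br)c3c(c2OCc2ccccc2)[C@H](Sc2c(C)cccc2C)[C@@H](OC(=O)c2cc(OCc4ccccc4)c(OCc4ccccc4)c(OCc4ccccc4)c2)[C@@H](c2ccc(OCc4ccccc4)c(OCc4ccccc4)c2)O3)c2c(OCc3ccccc3)cc(OCc3ccccc3)c(Br)c2O[C@@H]1c1ccc(OCc2ccccc2)c(OCc2ccccc2)c1)c1cc(OCc2ccccc2)c(OCc2ccccc2)c(OCc2ccccc2)c1
F2 | step 11 | all-benzyl protected trimer with bromine at C8 of the top and middle units | O=C(O[C@@H]1[C@@H](c2c(OCc4ccccc4)c(Br)c3c(c2OCc2ccccc2)[C@H](c2c(OCc4ccccc4)cc(OCc4ccccc4)c5c2O[C@H](c2ccc(OCc4ccccc4)c(OCc4ccccc4)c2)[C@H](OC(=O)c2cc(OCc4ccccc4)c(OCc4ccccc4)c(OCc4ccccc4)c2)C5)[C@@H](OC(=O)c2cc(OCc4ccccc4)c(OCc4ccccc4)c(OCc4ccccc4)c2)[C@@H](c2ccc(OCc4ccccc4)c(OCc4ccccc4)c2)O3)c2c(OCc3ccccc3)cc(OCc3ccccc3)c(Br)c2O[C@@H]1c1ccc(OCc2ccccc2)c(OCc2ccccc2)c1)c1cc(OCc2ccccc2)c(OCc2ccccc2)c(OCc2ccccc2)c1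
F3 | step 4 | methyl (2R,3S)-2-[3,4-bis(benzyloxy)phenyl]-4,6-bis{[3,4-bis(benzyloxy)phenyl]methoxy}-5,7-dibromo-2,3-dihydro-1-benzofuran-3-carboxylate (mirror image of 8) | COC(=O)[C@H]1c2c(OCc3ccc(OCc4ccccc4)c(OCc4ccccc4)c3)c(Br)c(OCc3ccc(OCc4ccccc4)c(OCc4ccccc4)c3)c(Br)c2O[C@H]1c1ccc(OCc2ccccc2)c(OCc2ccccc2)c1
F4 | step 12 | analogue of 20 with 4β-(2-ethoxyethoxy) in place of the arylsulfanyl group on the middle unit | O=C(O[C@@H]1[C@@H](c2c(OCc4ccccc4)c(Br)c3c(c2OCc2ccccc2)[C@H](OCCOCC)[C@@H](OC(=O)c2cc(OCc4ccccc4)c(OCc4ccccc4)c(OCc4ccccc4)c2)[C@@H](c2ccc(OCc4ccccc4)c(OCc4ccccc4)c2)O3)c2c(OCc3ccc(OCc4ccccc4)c(OCc4ccccc4)c3)c(Br)c(OCc3ccc(OCc4ccccc4)c(OCc4ccccc4)c3)c(Br)c2O[C@@H]1c1ccc(OCc2ccccc2)c(OCc2ccccc2)c1)c1cc(OCc2ccccc2)c(OCc2ccccc2)c(OCc2ccccc2)c1
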